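**Conventions.** Flavanone numbering is used throughout: unprimed locants for the 5,7-dihydroxy unit, double-primed locants for the 7''-methoxy unit. SEM = [2-(trimethylsilyl)ethoxy]methyl; PMB = 4-methoxybenzyl.

## Analysis of the target

The target is a 3,3''-biflavanone: two 2-(4-methoxyphenyl)chroman-4-one units joined by one single bond between C3 and C3''. Ring A of the first unit carries 5,7-dihydroxy groups and ring A of the second 5''-hydroxy-7''-methoxy, so the halves differ only at O7. The four stereocentres C2, C3, C3'' and C2'' are contiguous and all R. In each ring C the 4-methoxyphenyl group at C2 and the other flavanone unit at C3 lie on the same face (2,3-cis), and the two halves have the same handedness. The 2,3-cis arrangement is the less stable one: C3–H is α to the C4 ketone and β to the ring oxygen, so acid or base can epimerise C3 or open ring C by retro-oxa-Michael reaction, and an open β-hydroxy ketone form can undergo retro-aldol cleavage or dehydration. In addition, C2–O1 is a 4-methoxybenzylic ether that ionises easily, and the phloroglucinol-type rings A are oxidisable and nucleophilic at carbon. The synthesis is hard because a crowded C3–C3'' bond is flanked by four stereocentres, two cis relationships must be set kinetically in one absolute sense, and two almost identical rings A must be told apart. The strategy rests on one feature: C2–C3 and C2''–C3'' each join a benzylic, oxygen-bearing carbon to a carbon that becomes allylic once C4 and C4'' are written as =CH2-bearing alkene carbons, which is the retron of a [2,3]-Wittig rearrangement of an allyl 4-methoxybenzyl ether.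

## Retrosynthetic reasoning

**End game (23 ⇒ 22 ⇒ 20).** The last step only removes three benzyl groups from 22 under neutral hydrogenolysis, so the epimerisable cis-flavanone is never exposed to acid or base. The two C4 ketones of 22 are traced back to the exocyclic methylene groups of 20. As long as C4 and C4'' are alkene carbons, C3 and C3'' cannot enolise and no aldol-type fragmentation is possible. The forward reaction has to cleave two 1,1-disubstituted alkenes next to electron-rich rings, which is why the free phenols of 19 are benzylated to 20 first.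

**Rings C (19 ⇒ 18).** The bonds O1–C2 and O1''–C2'' are cut. They are the only ring bonds whose formation can be stereospecific at C2 without touching C3, and cutting them turns the tricyclic problem into an acyclic one. The forward reaction is a double Mitsunobu etherification with inversion. A conformational analysis shows which open-chain isomer is needed: for a 2,3-cis ring formed with inversion, the carbinol oxygen and the C3–C3'' bond must be anti when the chain aryl–C2–C3–C4 is drawn in zigzag. That is the (1S,2S,3S,4S)-diol 18. A syn arrangement of these groups would close to the 2,3-trans series.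

**Phenol unmasking (18 ⇒ 17).** The five phenols must be freed in the presence of two secondary 4-methoxybenzylic alcohols and two 1-arylvinyl groups, all of which are ruined by protic acid (ionisation at C2, alkene migration into conjugation). The phenols are therefore carried as SEM acetals in 17. These direct ortho-lithiation as other alkoxymethyl acetals do but are removed by fluoride under basic, non-ionising conditions.

**Key disconnection (17 ⇒ 15).** C2–C3 and C2''–C3'' are cut together. Each is the σ-bond formed when a lithiated PMB ether carbon attacks the far alkene carbon of its allyl ether. Two skeletal bonds and all four stereocentres arise in one operation from the flat, stereochemically simple diene 15. The alkene geometry decides the relative configuration. With the 4-methoxyphenyl group exo in the envelope transition state, a C3 substituent cis to the CH2O group ends up syn to the new hydroxyl, and one trans to it ends up anti. The anti,anti diol 17 therefore requires the (2E,4E) geometry of 15, in which each ring-A aryl group is cis to the diene chain. Z geometry at either alkene would lead to the syn relationship in that half and, after inversion, to a 2,3-trans ring. The forward reaction also needs one absolute sense in both shifts, which an external chiral ligand on lithium has to supply.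

**Ether formation (15 ⇒ 13 + 14).** The two O–CH2Ar bonds are cut. A double Williamson etherification of diol 13 with two molecules of chloride 14 installs both carbanion precursors, which are also the two rings B, in one step.

**Diene assembly (13 ⇒ 12 + 8; 12 ⇒ 11; 11 ⇒ 10 + 4; 10 ⇒ 9).** The two aryl–alkenyl bonds are cut. The required geometry (aryl cis to the chain, H cis to CH2OH) corresponds to an anti addition of aryl and hydrogen across each triple bond of 9. A syn-hydroarylation would give the wrong isomer. The route therefore uses hydroxyl-directed, ruthenium-catalysed trans-hydrostannation, which places tin on the carbon next to the CH2OH group and trans to the new hydrogen, followed by Stille coupling with retention. Doing this one alkyne at a time (9 → 10 → 11 → 12 → 13) puts two different rings A on the two ends without any late differentiation.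

**Rings A (4 ⇒ 2 ⇒ 1; 8 ⇒ 6 ⇒ 5).** The aryl iodides 4 and 8 come from 1 and 5 by acetal formation and directed ortho-lithiation/iodination. In 2 all three ring positions are equivalent. In 6 the position between the two acetal oxygens is the most activated. The O7/O7'' difference is thus fixed in the first steps.

## Alternatives that were turned down

**Alternative 1: Mitsunobu closure at the ketone oxidation level.** The disconnection is again O1–C2 and O1''–C2'', but on the open bis-β-hydroxy ketone A2. A phosphine–azodicarboxylate redox pair would close both rings with inversion to the 7-O-benzyl ether A1, and one hydrogenolysis would finish the synthesis.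
- For it: the end game is two to three steps shorter, no alkene surrogate or oxidative cleavage is needed, and no thermally labile 1,5-diene is passed. On these points it is stronger than the chosen route.
- Against it: to reach the cis,cis target by inversion, A2 must be the anti,anti bis-aldol, the harder one to make. Its two central stereocentres are α to aryl ketones, and each half of A2 can revert by retro-aldol reaction or lose water by β-elimination, also under the basic betaine of the closure itself. How the four centres of A2 would be set stereoselectively remains an open problem.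
- Comparison: the chosen route performs the same ring closure on 18, where C4 and C4'' are alkene carbons, so C3 and C3'' are configurationally secure, and the four centres come from alkene geometry in a single step.

**Alternative 2: rings A formed last from dioxinone arms.** The disconnection is C4a–C5 and C4a''–C5''. Heating the bis-dioxinone A4 would trigger two cycloreversions that unmask ketene carbons. These are attacked by C4a and C4a'', and aromatisation gives the 7''-O-demethyl compound A3.
- For it: it avoids all hindered aryl–alkenyl couplings and every phenol protecting group. On that point it is stronger than the chosen route.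
- Against it: A3 has O7–H and O7''–H in practically identical surroundings, and the target needs a methyl group on O7'' only, so the last step would be a statistical alkylation. The cis C2/C3 centres would also have to survive temperatures above 100 °C in a ring that can open by retro-oxa-Michael reaction. A stereocontrolled synthesis of A4 would still have to be devised.
- Comparison: the chosen strategy distinguishes the two rings A from the first steps (4 versus 8) and sets the stereocentres at −78 °C.

**Alternative 3: aryl ether closure by fluoride displacement.** The disconnection is O1–C8a and O1''–C8a''. A base would convert the diol A6 into alkoxides that displace the ortho fluorides, giving A5 with C2 and C2'' retained.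
- For it: no substitution takes place at the ionisable 4-methoxybenzylic carbon, which is clearly better than any Mitsunobu closure. It also starts from the syn,syn aldol, the isomer standard aldol methods deliver.
- Against it: the alkoxide of a β-hydroxy ketone under strong base invites retro-aldol cleavage and enolisation at C3 and C3'', which is fatal for a kinetic cis product. The fluoroarene rings of A6 carry two donor alkoxy groups each and are poor substrates for the displacement. A5 also needs a selective O5'' demethylation with a boron halide in the presence of three other aryl methyl ethers and an acid-labile cis-flavanone.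
- Comparison: the chosen route closes the rings under nearly neutral conditions before any ketone exists. It pays for this with the ionisation risk at C2 and C2''.

Key step: step 10

**Remark on the ligand.** The sense of induction of the alkyllithium–bis(oxazoline) base cannot be derived for this substrate; the ligand enantiomer used is the one that proves to lead to the series drawn.

## Route

**Step 1**
Reactants: 1 phloroglucinol
Product: 2 1,3,5-tris{[2-(trimethylsilyl)ethoxy]methoxy}benzene
Conditions: SEMCl (3.6 equiv), i-Pr2NEt, DMF, 0 °C → rt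
Reagents that add atoms: 2-(trimethylsilyl)ethoxymethyl chloride, C[Si](C)(C)CCOCCl
Why: O-alkylation of the three phenols with a reactive α-chloro ether under amine base (acetal protection); the mild base limits C-alkylation of the phloroglucinol ring.

**Step 2**
Reactants: 2 1,3,5-tris{[2-(trimethylsilyl)ethoxy]methoxy}benzene
Product: 4 2-iodo-1,3,5-tris{[2-(trimethylsilyl)ethoxy]methoxy}benzene, via aryllithium 3 (not isolated)
Conditions: n-BuLi, THF, 0 °C; then I2, −78 °C → rt
Reagents that add atoms: iodine, II
Why: Directed ortho-metalation between two chelating acetal oxygens followed by iodinolysis; the three ring positions of 2 are equivalent, so only one iodide can form.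

**Step 3**
Reactants: 5 5-methoxyresorcinol
Product: 6 1-methoxy-3,5-bis{[2-(trimethylsilyl)ethoxy]methoxy}benzene
Conditions: SEMCl (2.4 equiv), i-Pr2NEt, DMF, 0 °C → rt
Reagents that add atoms: 2-(trimethylsilyl)ethoxymethyl chloride, C[Si](C)(C)CCOCCl
Why: Acetal protection of both phenols as in step 1.

**Step 4**
Reactants: 6 1-methoxy-3,5-bis{[2-(trimethylsilyl)ethoxy]methoxy}benzene
Product: 8 2-iodo-5-methoxy-1,3-bis{[2-(trimethylsilyl)ethoxy]methoxy}benzene, via aryllithium 7 (not isolated)
Conditions: n-BuLi, TMEDA, THF, 0 °C; then I2, −78 °C → rt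
Reagents that add atoms: iodine, II
Why: Directed ortho-metalation; the position flanked by two acetal groups, each a stronger director than methoxy, should be lithiated in preference to the two positions next to the methyl ether, and iodine traps the aryllithium.

**Step 5**
Reactants: 9 hexa-2,4-diyne-1,6-diol (threefold excess)
Product: 10 (Z)-2-(tributylstannyl)hex-2-en-4-yne-1,6-diol
Conditions: Bu3SnH (slow addition, limiting), [(C5Me5)RuCl]4 (cat.), CH2Cl2, rt
Reagents that add atoms: tributyltin hydride, CCCC[SnH](CCCC)CCCC
Why: Ruthenium-catalysed trans-hydrostannation of a propargylic alcohol; the hydroxyl group, hydrogen-bonded to the chloride ligand, steers tin to the adjacent alkyne carbon and H and Sn add anti, so tin ends up cis to the remaining alkyne; the excess of the cheap, easily recovered diol 9 holds the reaction at mono-addition.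

**Step 6**
Reactants: 10 (Z)-2-(tributylstannyl)hex-2-en-4-yne-1,6-diol; 4 2-iodo-1,3,5-tris{[2-(trimethylsilyl)ethoxy]methoxy}benzene
Product: 11 (E)-2-(2,4,6-tris{[2-(trimethylsilyl)ethoxy]methoxy}phenyl)hex-2-en-4-yne-1,6-diol
Conditions: Pd(PtBu3)2 (cat.), CuI (cat.), CsF, DMF, 45 °C
Reagents that add atoms: none
Why: Stille coupling with copper and fluoride assistance, conditions suited to hindered aryl halides and α-branched alkenylstannanes; the alkenyl group is transferred with retention, so the aryl group takes the place of tin, cis to the alkyne.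

**Step 7**
Reactants: 11 (E)-2-(2,4,6-tris{[2-(trimethylsilyl)ethoxy]methoxy}phenyl)hex-2-en-4-yne-1,6-diol
Product: 12 (2E,4Z)-2-(2,4,6-tris{[2-(trimethylsilyl)ethoxy]methoxy}phenyl)-5-(tributylstannyl)hexa-2,4-diene-1,6-diol
Conditions: Bu3SnH, [(C5Me5)RuCl]4 (cat.), CH2Cl2, rt
Reagents that add atoms: tributyltin hydride, CCCC[SnH](CCCC)CCCC
Why: Second hydroxyl-directed trans-hydrostannation, now of a 1,3-enyne carrying a propargylic alcohol; tin is delivered next to the C6 hydroxymethyl group and anti to the new hydrogen, that is, cis to the diene chain.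

**Step 8**
Reactants: 12 (2E,4Z)-2-(2,4,6-tris{[2-(trimethylsilyl)ethoxy]methoxy}phenyl)-5-(tributylstannyl)hexa-2,4-diene-1,6-diol; 8 2-iodo-5-methoxy-1,3-bis{[2-(trimethylsilyl)ethoxy]methoxy}benzene
Product: 13 (2E,4E)-2-(2,4,6-tris{[2-(trimethylsilyl)ethoxy]methoxy}phenyl)-5-(4-methoxy-2,6-bis{[2-(trimethylsilyl)ethoxy]methoxy}phenyl)hexa-2,4-diene-1,6-diol
Conditions: Pd(PtBu3)2 (cat.), CuI (cat.), CsF, DMF, 45 °C
Reagents that add atoms: none
Why: Stille coupling with retention as in step 6; both aryl groups now sit cis to the diene chain and both CH2OH groups trans to it, the geometry the key step requires.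

**Step 9**
Reactants: 13 (2E,4E)-2,5-diarylhexa-2,4-diene-1,6-diol; 14 4-methoxybenzyl chloride (two equivalents, one for each hydroxyl group)
Product: 15 (2E,4E)-1,6-bis[(4-methoxybenzyl)oxy]-2-(2,4,6-tris{[2-(trimethylsilyl)ethoxy]methoxy}phenyl)-5-(4-methoxy-2,6-bis{[2-(trimethylsilyl)ethoxy]methoxy}phenyl)hexa-2,4-diene
Conditions: NaH (2.5 equiv), 14 (2.4 equiv), Bu4NI (cat.), THF–DMF, 0 °C → rt
Reagents that add atoms: 4-methoxybenzyl chloride (the second equivalent of 14), COc1ccc(CCl)cc1
Why: Double Williamson etherification: each of the two primary allylic alkoxides of 13 displaces chloride from one molecule of the benzylic chloride 14, so two molecules of 14 are consumed per molecule of diol; no stereocentre or alkene geometry is affected.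

**Step 10**
Reactants: 15 (2E,4E)-bis(4-methoxybenzyl) ether
Product: 17 (1S,2S,3S,4S)-1,4-bis(4-methoxyphenyl)-2-[1-(2,4,6-tris{[2-(trimethylsilyl)ethoxy]methoxy}phenyl)ethenyl]-3-[1-(4-methoxy-2,6-bis{[2-(trimethylsilyl)ethoxy]methoxy}phenyl)ethenyl]butane-1,4-diol, via mono-rearranged lithium alkoxide 16 (not isolated)
Conditions: t-BuLi, the 2,2'-(pentane-3,3-diyl)bis(4-isopropyl-4,5-dihydro-1,3-oxazole) antipode that gives the (1S,2S,3S,4S)-diol, hexane–toluene, −78 °C; then aq. NH4Cl
Reagents that add atoms: none
Why: The lithium base removes one benzylic proton next to oxygen, and the carbanion carbon bonds to C3 while the C–O bond to the allylic CH2 breaks, suprafacially through a five-membered envelope transition state, which moves the alkene to C4=CH2; the second ether of alkoxide 16 rearranges in the same way. The closest known reaction is the enantioselective [2,3]-Wittig rearrangement of allyl benzyl ethers induced by alkyllithium–bis(oxazoline) bases. No ring is closed. The relative configuration within each pair (C2/C3 and C2''/C3'') follows from the E geometry: with the 4-methoxyphenyl group exo in the envelope, a C3 substituent trans to the CH2O group ends up anti to the new hydroxyl, and the ring-A aryl group on C4, held perpendicular to the allyl plane by its two ortho substituents, blocks the endo position and reinforces this preference. The absolute configuration at C2 and C2'', and with it that of C3 and C3'', is set by the chiral ligand on lithium. The C3/C3'' relation requires both shifts to take the same absolute course; a mismatched second shift leads into a pseudo-meso diastereomeric series that is removed by chromatography, which also raises the enantiomeric purity of the wanted isomer. The step needs benzylic rather than allylic or aryl lithiation and [2,3]- rather than [1,2]-shift, both of which −78 °C and a hydrocarbon medium favour.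

**Step 11**
Reactants: 17 (1S,2S,3S,4S)-diol, five SEM groups
Product: 18 (1S,2S,3S,4S)-1,4-bis(4-methoxyphenyl)-2-[1-(2,4,6-trihydroxyphenyl)ethenyl]-3-[1-(2,6-dihydroxy-4-methoxyphenyl)ethenyl]butane-1,4-diol
Conditions: Bu4NF, H2NCH2CH2NH2, THF–DMPU, 60 °C, argon; then aq. NH4Cl
Reagents that add atoms: none
Why: Fluoride attacks silicon, ethene is lost and the hemiacetal anion collapses to phenoxide and formaldehyde (fluoride-induced SEM cleavage); the basic medium leaves the 4-methoxybenzylic carbinols and the 1-arylvinyl groups intact, and the diamine takes up formaldehyde before it can hydroxymethylate the phloroglucinol rings.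

**Step 12**
Reactants: 18 pentaphenol diol
Product: 19 (2R,3S)-3-[(2R,3S)-5-hydroxy-7-methoxy-2-(4-methoxyphenyl)-4-methylidenechroman-3-yl]-2-(4-methoxyphenyl)-4-methylidenechromane-5,7-diol
Conditions: PPh3, DIAD, THF–toluene (high dilution), −20 → 0 °C
Reagents that add atoms: none
Why: Double Mitsunobu cyclodehydration; each alkoxyphosphonium ion is displaced by an ortho phenoxide through a six-membered transition state with inversion at C2 and C2'', which places each 4-methoxyphenyl group cis to the C3–C3'' bond; the two ortho hydroxyls of each ring A are equivalent by rotation, and C3 and C3'' are not touched (they are S in 19 and R in the target only because C4 changes later from an alkene carbon to a ketone carbon, which alters the priority order).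

**Step 13**
Reactants: 19 bis(4-methylidene-flavan) triphenol
Product: 20 (2R,3S)-5,7-bis(benzyloxy)-3-[(2R,3S)-5-(benzyloxy)-7-methoxy-2-(4-methoxyphenyl)-4-methylidenechroman-3-yl]-2-(4-methoxyphenyl)-4-methylidenechromane
Conditions: BnBr (3.6 equiv), K2CO3, DMF, 0 °C → rt
Reagents that add atoms: benzyl bromide, BrCc1ccccc1
Why: O-benzylation of the three phenols shields the electron-rich rings from periodate in the next step; no enolisable centre exists yet, so the base is harmless, and 19 and 20 are handled at or below room temperature without storage because they are 2,5-diaryl-1,5-dienes that could undergo Cope rearrangement on heating.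

**Step 14**
Reactants: 20 tri-O-benzyl bis(4-methylidene-flavan)
Product: 22 (2R,3R)-5,7-bis(benzyloxy)-3-[(2R,3R)-5-(benzyloxy)-7-methoxy-2-(4-methoxyphenyl)-4-oxochroman-3-yl]-2-(4-methoxyphenyl)chroman-4-one, via bis(4-hydroxy-4-hydroxymethyl) tetraol 21 (not isolated)
Conditions: OsO4 (cat.), NaIO4, 2,6-lutidine, 1,4-dioxane–H2O, rt
Reagents that add atoms: osmium tetroxide, O=[Os](=O)(=O)=O (its oxygen is replenished by sodium periodate, [Na+].[O-]I(=O)(=O)=O)
Why: Lemieux–Johnson oxidation: osmylation of the two 1,1-disubstituted alkenes and periodate cleavage of the diols 21 to the ketones and formaldehyde; the lutidine buffer keeps the medium near neutral so that the new α-stereocentres C3 and C3'' of the cis-flavanone are not epimerised.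

**Step 15**
Reactants: 22 tri-O-benzyl biflavanone
Product: 23 (2R,3R)-5,7-dihydroxy-3-[(2R,3R)-5-hydroxy-7-methoxy-2-(4-methoxyphenyl)-4-oxochroman-3-yl]-2-(4-methoxyphenyl)chroman-4-one (target)
Conditions: H2 (1 atm), Pd/C (10 wt% Pd on carbon), EtOAc–MeOH, rt
Reagents that add atoms: none
Why: Hydrogenolysis of the three benzyl aryl ethers under neutral conditions; the methyl ethers, the aryl ketones and the four stereocentres should be untouched if the reaction is stopped at the uptake of three equivalents.

## Compound list

1 | phloroglucinol (benzene-1,3,5-triol) | Oc1cc(O)cc(O)c1 | starting material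
2 | 1,3,5-tris{[2-(trimethylsilyl)ethoxy]methoxy}benzene | C[Si](C)(C)CCOCOc1cc(OCOCC[Si](C)(C)C)cc(OCOCC[Si](C)(C)C)c1 | intermediate
3 | 2,4,6-tris{[2-(trimethylsilyl)ethoxy]methoxy}phenyllithium | [Li]c1c(OCOCC[Si](C)(C)C)cc(OCOCC[Si](C)(C)C)cc1OCOCC[Si](C)(C)C | intermediate (not isolated)
4 | 2-iodo-1,3,5-tris{[2-(trimethylsilyl)ethoxy]methoxy}benzene | Ic1c(OCOCC[Si](C)(C)C)cc(OCOCC[Si](C)(C)C)cc1OCOCC[Si](C)(C)C | intermediate
5 | 5-methoxyresorcinol (5-methoxybenzene-1,3-diol) | COc1cc(O)cc(O)c1 | starting material
6 | 1-methoxy-3,5-bis{[2-(trimethylsilyl)ethoxy]methoxy}benzene | COc1cc(OCOCC[Si](C)(C)C)cc(OCOCC[Si](C)(C)C)c1 | intermediate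
7 | 4-methoxy-2,6-bis{[2-(trimethylsilyl)ethoxy]methoxy}phenyllithium | [Li]c1c(OCOCC[Si](C)(C)C)cc(OC)cc1OCOCC[Si](C)(C)C | intermediate (not isolated)
8 | 2-iodo-5-methoxy-1,3-bis{[2-(trimethylsilyl)ethoxy]methoxy}benzene | Ic1c(OCOCC[Si](C)(C)C)cc(OC)cc1OCOCC[Si](C)(C)C | intermediate
9 | hexa-2,4-diyne-1,6-diol | OCC#CC#CCO | starting material
10 | (Z)-2-(tributylstannyl)hex-2-en-4-yne-1,6-diol | OC/C(=C/C#CCO)[Sn](CCCC)(CCCC)CCCC | intermediate
11 | (E)-2-(2,4,6-tris{[2-(trimethylsilyl)ethoxy]methoxy}phenyl)hex-2-en-4-yne-1,6-diol | OC/C(=C/C#CCO)c1c(OCOCC[Si](C)(C)C)cc(OCOCC[Si](C)(C)C)cc1OCOCC[Si](C)(C)C | intermediate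
12 | (2E,4Z)-2-(2,4,6-tris{[2-(trimethylsilyl)ethoxy]methoxy}phenyl)-5-(tributylstannyl)hexa-2,4-diene-1,6-diol | OC/C(=C/C=C(/CO)[Sn](CCCC)(CCCC)CCCC)c1c(OCOCC[Si](C)(C)C)cc(OCOCC[Si](C)(C)C)cc1OCOCC[Si](C)(C)C | intermediate
13 | (2E,4E)-2-(2,4,6-tris{[2-(trimethylsilyl)ethoxy]methoxy}phenyl)-5-(4-methoxy-2,6-bis{[2-(trimethylsilyl)ethoxy]methoxy}phenyl)hexa-2,4-diene-1,6-diol | OC/C(=C/C=C(/CO)c1c(OCOCC[Si](C)(C)C)cc(OC)cc1OCOCC[Si](C)(C)C)c1c(OCOCC[Si](C)(C)C)cc(OCOCC[Si](C)(C)C)cc1OCOCC[Si](C)(C)C | intermediate
14 | 4-methoxybenzyl chloride | COc1ccc(CCl)cc1 | starting material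
15 | (2E,4E)-1,6-bis[(4-methoxybenzyl)oxy]-2-(2,4,6-tris{[2-(trimethylsilyl)ethoxy]methoxy}phenyl)-5-(4-methoxy-2,6-bis{[2-(trimethylsilyl)ethoxy]methoxy}phenyl)hexa-2,4-diene | COc1ccc(COC/C(=C/C=C(/COCc2ccc(OC)cc2)c2c(OCOCC[Si](C)(C)C)cc(OC)cc2OCOCC[Si](C)(C)C)c2c(OCOCC[Si](C)(C)C)cc(OCOCC[Si](C)(C)C)cc2OCOCC[Si](C)(C)C)cc1 | intermediate
16 | lithium (1S,2S,3E)-alkoxide after the first shift: 5-[(4-methoxybenzyl)oxy]-1-(4-methoxyphenyl)-2-[1-(2,4,6-tris{SEM-oxy}phenyl)ethenyl]-4-(4-methoxy-2,6-bis{SEM-oxy}phenyl)pent-3-en-1-olate (drawn for the ether next to the tris-acetal ring reacting first; the other order is equally possible) | COc1ccc([C@@H]([O-])[C@H](C(=C)c2c(OCOCC[Si](C)(C)C)cc(OCOCC[Si](C)(C)C)cc2OCOCC[Si](C)(C)C)/C=C(/COCc2ccc(OC)cc2)c2c(OCOCC[Si](C)(C)C)cc(OC)cc2OCOCC[Si](C)(C)C)cc1.[Li+] | intermediate (not isolated)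
17 | (1S,2S,3S,4S)-1,4-bis(4-methoxyphenyl)-2-[1-(2,4,6-tris{[2-(trimethylsilyl)ethoxy]methoxy}phenyl)ethenyl]-3-[1-(4-methoxy-2,6-bis{[2-(trimethylsilyl)ethoxy]methoxy}phenyl)ethenyl]butane-1,4-diol | COc1ccc([C@@H](O)[C@H](C(=C)c2c(OCOCC[Si](C)(C)C)cc(OCOCC[Si](C)(C)C)cc2OCOCC[Si](C)(C)C)[C@@H](C(=C)c2c(OCOCC[Si](C)(C)C)cc(OC)cc2OCOCC[Si](C)(C)C)[C@H](O)c2ccc(OC)cc2)cc1 | intermediate
18 | (1S,2S,3S,4S)-1,4-bis(4-methoxyphenyl)-2-[1-(2,4,6-trihydroxyphenyl)ethenyl]-3-[1-(2,6-dihydroxy-4-methoxyphenyl)ethenyl]butane-1,4-diol | COc1ccc([C@@H](O)[C@H](C(=C)c2c(O)cc(O)cc2O)[C@@H](C(=C)c2c(O)cc(OC)cc2O)[C@H](O)c2ccc(OC)cc2)cc1 | intermediate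
19 | (2R,3S)-3-[(2R,3S)-5-hydroxy-7-methoxy-2-(4-methoxyphenyl)-4-methylidenechroman-3-yl]-2-(4-methoxyphenyl)-4-methylidenechromane-5,7-diol | COc1ccc([C@@H]2Oc3cc(O)cc(O)c3C(=C)[C@@H]2[C@H]2C(=C)c3c(O)cc(OC)cc3O[C@H]2c2ccc(OC)cc2)cc1 | intermediate
20 | (2R,3S)-5,7-bis(benzyloxy)-3-[(2R,3S)-5-(benzyloxy)-7-methoxy-2-(4-methoxyphenyl)-4-methylidenechroman-3-yl]-2-(4-methoxyphenyl)-4-methylidenechromane | COc1ccc([C@@H]2Oc3cc(OCc4ccccc4)cc(OCc4ccccc4)c3C(=C)[C@@H]2[C@H]2C(=C)c3c(OCc4ccccc4)cc(OC)cc3O[C@H]2c2ccc(OC)cc2)cc1 | intermediate
21 | (2R,3R,2''R,3''R)-tetraol: 20 with each C4=CH2 replaced by C4(OH)(CH2OH), configuration at C4 and C4'' not defined | COc1ccc([C@@H]2Oc3cc(OCc4ccccc4)cc(OCc4ccccc4)c3C(O)(CO)[C@@H]2[C@H]2C(O)(CO)c3c(OCc4ccccc4)cc(OC)cc3O[C@H]2c2ccc(OC)cc2)cc1 | intermediate (not isolated)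
22 | (2R,3R)-5,7-bis(benzyloxy)-3-[(2R,3R)-5-(benzyloxy)-7-methoxy-2-(4-methoxyphenyl)-4-oxochroman-3-yl]-2-(4-methoxyphenyl)chroman-4-one | COc1ccc([C@@H]2Oc3cc(OCc4ccccc4)cc(OCc4ccccc4)c3C(=O)[C@@H]2[C@H]2C(=O)c3c(OCc4ccccc4)cc(OC)cc3O[C@H]2c2ccc(OC)cc2)cc1 | intermediate
23 | (2R,3R)-5,7-dihydroxy-3-[(2R,3R)-5-hydroxy-7-methoxy-2-(4-methoxyphenyl)-4-oxochroman-3-yl]-2-(4-methoxyphenyl)chroman-4-one (CNP0184936.2) | COc1ccc([C@@H]2Oc3cc(O)cc(O)c3C(=O)[C@@H]2[C@H]2C(=O)c3c(O)cc(OC)cc3O[C@H]2c2ccc(OC)cc2)cc1 | target

## Step count and least certain steps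

Total: 15 steps. Longest linear sequence: 12 steps (steps 1, 2 and 6 to 15, from phloroglucinol 1).

**Step 10 (key step).** Several things can go wrong at once.
- Lithiation may occur at the wrong site: at a ring-A C–H flanked by two oxygen substituents, or at the allylic OCH2 group, whose anion is stabilised by the diene.
- Some [1,2]-shift may compete.
- Enantio-induction may be weak, because ten acetal oxygens compete with the chiral ligand for lithium.
- The second shift may take the mismatched course.

Fallback: from 15, run the rearrangement with an achiral base (n-BuLi, THF, −78 °C), where only the geometry-derived relative configuration is needed. This gives 17 as a racemate together with its mirror image, the (1R,2R,3R,4R)-diol F1. The enantiomers are separated by preparative chromatography on a cellulose carbamate chiral stationary phase, and the route is rejoined at 17.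

**Step 12.** The alkoxyphosphonium ions are 4-methoxybenzylic. Ionisation before displacement would lead to ring closure through the cation and thus to loss of the inversion course, which should favour the 2,3-trans ring. β-Elimination of the activated hydroxyl is a second escape. Fallback: carry a less electron-rich ring B through the closure and install the methoxy groups afterwards. From 13, etherification with two equivalents of 4-chlorobenzyl chloride (NaH, THF–DMF) gives the bis(4-chlorobenzyl) ether F2. Rearrangement as in step 10, helped by the more acidic benzylic position, gives the (1S,2S,3S,4S)-diol F3, and removal of the acetals as in step 11 gives the pentaphenol F4. Mitsunobu closure, now at a 4-chlorobenzylic carbon that does not ionise, gives the bis(4-chlorophenyl) bis(methylidene-flavan) F5, which is benzylated as in step 13 to the tribenzyl ether F6. Both aryl chlorides are then converted into methyl ethers by palladium-catalysed C–O coupling with methanol (Pd2(dba)3, tBuBrettPhos, NaOtBu, MeOH, 1,4-dioxane, at most 50 °C, short reaction time because of the 1,5-diene), and the route is rejoined at 20.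

**Step 11.** Five acetals must be cleaved. Incomplete cleavage, C-hydroxymethylation of the freed phloroglucinol rings by formaldehyde, and slow Cope rearrangement of the 1,5-diene during prolonged heating are the likely failures. Fallback: from 17, exchange the acetals for silyl groups with Me3SiOTf and 2,2'-bipyridyl (CH2Cl2, 0 °C). This gives the heptakis(trimethylsilyl) ether F7 while each CH2O unit is bound as an N-alkoxymethyl bipyridinium salt, which is filtered off before any phenol is free. Mild desilylation (NH4F, MeOH, 0 °C) then gives 18, where the route is rejoined. No heating and no free formaldehyde are involved.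

**Step 6.** Both partners are hindered: an α-branched alkenylstannane and a di-ortho-substituted, electron-rich aryl iodide. Slow transmetalation would let protodestannylation or homocoupling take over. Fallback: invert the polarity. From 10, iododestannylation (I2, one equivalent, CH2Cl2, 0 °C, so that no free iodine is carried on to the electron-rich arene) gives (Z)-2-iodohex-2-en-4-yne-1,6-diol F8. Aryllithium 3 is quenched with B(OMe)3 and hydrolysed to the boronic acid F9. Suzuki–Miyaura coupling (Pd(OAc)2, SPhos, K3PO4, THF–H2O, 40 °C) gives 11, where the route is rejoined.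

**Step 8.** The concern is the same as in step 6, on a more valuable dienylstannane that is also more prone to protodestannylation. Fallback: from 12, iododestannylation gives the (2E,4Z)-5-iodo diene diol F10. The boronic acid F11 is made from aryllithium 7. Suzuki–Miyaura coupling as above gives 13, where the route is rejoined.

**Step 5.** Over-addition (hydrostannation of both alkynes) or loss of regiocontrol on a conjugated diyne would give mixtures that are hard to separate. Fallback: differentiate the two ends first. From 9, monosilylation (NaH, one equivalent, then t-BuMe2SiCl, THF) gives 6-[(tert-butyldimethylsilyl)oxy]hexa-2,4-diyn-1-ol F12. Only the alkyne next to the free hydroxyl is directed in the hydrostannation, which gives the stannane F13, and Stille coupling with 4 gives the aryl enyne F14. Fluoride removes the silyl ether, and the route is rejoined at 11.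

## Further compounds

F1 | step 10 | (1R,2R,3R,4R)-enantiomer of 17 | COc1ccc([C@H](O)[C@@H](C(=C)c2c(OCOCC[Si](C)(C)C)cc(OCOCC[Si](C)(C)C)cc2OCOCC[Si](C)(C)C)[C@H](C(=C)c2c(OCOCC[Si](C)(C)C)cc(OC)cc2OCOCC[Si](C)(C)C)[C@@H](O)c2ccc(OC)cc2)cc1
F2 | step 12 | (2E,4E)-1,6-bis[(4-chlorobenzyl)oxy]-2-(2,4,6-tris{SEM-oxy}phenyl)-5-(4-methoxy-2,6-bis{SEM-oxy}phenyl)hexa-2,4-diene | Clc1ccc(COC/C(=C/C=C(/COCc2ccc(Cl)cc2)c2c(OCOCC[Si](C)(C)C)cc(OC)cc2OCOCC[Si](C)(C)C)c2c(OCOCC[Si](C)(C)C)cc(OCOCC[Si](C)(C)C)cc2OCOCC[Si](C)(C)C)cc1
F3 | step 12 | (1S,2S,3S,4S)-1,4-bis(4-chlorophenyl) analogue of 17 | Clc1ccc([C@@H](O)[C@H](C(=C)c2c(OCOCC[Si](C)(C)C)cc(OCOCC[Si](C)(C)C)cc2OCOCC[Si](C)(C)C)[C@@H](C(=C)c2c(OCOCC[Si](C)(C)C)cc(OC)cc2OCOCC[Si](C)(C)C)[C@H](O)c2ccc(Cl)cc2)cc1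
F4 | step 12 | (1S,2S,3S,4S)-1,4-bis(4-chlorophenyl) analogue of 18 | Clc1ccc([C@@H](O)[C@H](C(=C)c2c(O)cc(O)cc2O)[C@@H](C(=C)c2c(O)cc(OC)cc2O)[C@H](O)c2ccc(Cl)cc2)cc1
F5 | step 12 | (2R,3S,2''R,3''S)-2,2''-bis(4-chlorophenyl) analogue of 19 | Clc1ccc([C@@H]2Oc3cc(O)cc(O)c3C(=C)[C@@H]2[C@H]2C(=C)c3c(O)cc(OC)cc3O[C@H]2c2ccc(Cl)cc2)cc1
F6 | step 12 | (2R,3S,2''R,3''S)-2,2''-bis(4-chlorophenyl) analogue of 20 | Clc1ccc([C@@H]2Oc3cc(OCc4ccccc4)cc(OCc4ccccc4)c3C(=C)[C@@H]2[C@H]2C(=C)c3c(OCc4ccccc4)cc(OC)cc3O[C@H]2c2ccc(Cl)cc2)cc1
F7 | step 11 | heptakis(trimethylsilyl) ether of 18 | COc1ccc([C@@H](O[Si](C)(C)C)[C@H](C(=C)c2c(O[Si](C)(C)C)cc(O[Si](C)(C)C)cc2O[Si](C)(C)C)[C@@H](C(=C)c2c(O[Si](C)(C)C)cc(OC)cc2O[Si](C)(C)C)[C@H](O[Si](C)(C)C)c2ccc(OC)cc2)cc1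
F8 | step 6 | (Z)-2-iodohex-2-en-4-yne-1,6-diol | OC/C(I)=C/C#CCO
F9 | step 6 | (2,4,6-tris{[2-(trimethylsilyl)ethoxy]methoxy}phenyl)boronic acid | OB(O)c1c(OCOCC[Si](C)(C)C)cc(OCOCC[Si](C)(C)C)cc1OCOCC[Si](C)(C)C
F10 | step 8 | (2E,4Z)-5-iodo-2-(2,4,6-tris{[2-(trimethylsilyl)ethoxy]methoxy}phenyl)hexa-2,4-diene-1,6-diol | OC/C(=C/C=C(/CO)I)c1c(OCOCC[Si](C)(C)C)cc(OCOCC[Si](C)(C)C)cc1OCOCC[Si](C)(C)C
F11 | step 8 | (4-methoxy-2,6-bis{[2-(trimethylsilyl)ethoxy]methoxy}phenyl)boronic acid | OB(O)c1c(OCOCC[Si](C)(C)C)cc(OC)cc1OCOCC[Si](C)(C)C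
F12 | step 5 | 6-[(tert-butyldimethylsilyl)oxy]hexa-2,4-diyn-1-ol | OCC#CC#CCO[Si](C)(C)C(C)(C)C
F13 | step 5 | (Z)-6-[(tert-butyldimethylsilyl)oxy]-2-(tributylstannyl)hex-2-en-4-yn-1-ol | OC/C(=C/C#CCO[Si](C)(C)C(C)(C)C)[Sn](CCCC)(CCCC)CCCC
F14 | step 5 | (E)-6-[(tert-butyldimethylsilyl)oxy]-2-(2,4,6-tris{[2-(trimethylsilyl)ethoxy]methoxy}phenyl)hex-2-en-4-yn-1-ol | OC/C(=C/C#CCO[Si](C)(C)C(C)(C)C)c1c(OCOCC[Si](C)(C)C)cc(OCOCC[Si](C)(C)C)cc1OCOCC[Si](C)(C)C
A1 | alternative 1 | 7-O-benzyl ether of the target | COc1ccc([C@@H]2Oc3cc(OCc4ccccc4)cc(O)c3C(=O)[C@@H]2[C@H]2C(=O)c3c(O)cc(OC)cc3O[C@H]2c2ccc(OC)cc2)cc1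
A2 | alternative 1 | anti,anti bis-aldol: (2R,3R)-1-[4-(benzyloxy)-2,6-dihydroxyphenyl]-4-(2,6-dihydroxy-4-methoxyphenyl)-2,3-bis[(S)-hydroxy(4-methoxyphenyl)methyl]butane-1,4-dione | COc1ccc([C@@H](O)[C@H](C(=O)c2c(O)cc(OCc3ccccc3)cc2O)[C@@H](C(=O)c2c(O)cc(OC)cc2O)[C@H](O)c2ccc(OC)cc2)cc1
A3 | alternative 2 | 7''-O-demethyl analogue of the target (5,7-dihydroxy in both units) | COc1ccc([C@@H]2Oc3cc(O)cc(O)c3C(=O)[C@@H]2[C@H]2C(=O)c3c(O)cc(O)cc3O[C@H]2c2ccc(OC)cc2)cc1
A4 | alternative 2 | (2R,3R,2'R,3'R)-3,3'-linked bis{6-[(2,2-dimethyl-4-oxo-4H-1,3-dioxin-6-yl)methyl]-2-(4-methoxyphenyl)-2,3-dihydro-4H-pyran-4-one} | COc1ccc([C@@H]2OC(CC3=CC(=O)OC(C)(C)O3)=CC(=O)[C@@H]2[C@H]2C(=O)C=C(CC3=CC(=O)OC(C)(C)O3)O[C@H]2c2ccc(OC)cc2)cc1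
A5 | alternative 3 | 5,7-di-O-benzyl-5''-O-methyl ether of the target | COc1ccc([C@@H]2Oc3cc(OCc4ccccc4)cc(OCc4ccccc4)c3C(=O)[C@@H]2[C@H]2C(=O)c3c(OC)cc(OC)cc3O[C@H]2c2ccc(OC)cc2)cc1
A6 | alternative 3 | syn,syn bis-aldol with ortho-fluoroaryl ketones: (2R,3R)-1-[2,4-bis(benzyloxy)-6-fluorophenyl]-4-(2-fluoro-4,6-dimethoxyphenyl)-2,3-bis[(R)-hydroxy(4-methoxyphenyl)methyl]butane-1,4-dione | COc1ccc([C@H](O)[C@H](C(=O)c2c(F)cc(OCc3ccccc3)cc2OCc2ccccc2)[C@@H](C(=O)c2c(F)cc(OC)cc2OC)[C@@H](O)c2ccc(OC)cc2)cc1
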